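Ring atoms of the core are numbered C1 (ketone), C2 (amide-bearing), C3 (vinyl CH), C4 (carbinol), C5 and C6 (oxirane).
Retrosynthesis: cut the triene between its second and third carbon (Stille coupling of a core vinylstannane with a bromodienamide), remove the C5–C6 oxirane (hydroxyl-directed epoxidation of a p-quinol), cut the ring bond C3–C4 (aza-ene addition of the enamide carbon to a C4 ketone), then cut the upper amide N–CO bond.
Enabling feature: the enamide N–C2=C3 is a latent carbon nucleophile at C3, and C1(=O) and C4(–O) flank C5–C6 exactly as the 2- and 5-positions of a furan flank its 3,4-bond. A furan can therefore serve as a temporary ring that masks the cis-enedione C1(=O)–C6=C5–C4(=O) and holds C3 within reach of C4.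
Forward: a dienoyl chloride and a furyl nitrile are joined to a furyl enamide, singlet oxygen opens the furan, the six-membered ring closes at C3–C4, the oxirane is fused on, and the lower chain is joined last.
Stereochemistry: C4 comes from the chiral phosphoric acid in the ring closure, C5 and C6 from delivery of hydroperoxide by the C4 hydroxyl, and the alkene geometries from HWE olefination, syn-hydrostannylation and stereoretentive couplings.

Key step: step 7

Assumption: the sense of induction of the phosphoric acid in step 7 cannot be predicted with confidence; the route is written for the catalyst enantiomer that gives the (S)-carbinol 15.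

Step 1
Reactants: 1 cyclohexanecarboxaldehyde; 2 triethyl 4-phosphonocrotonate
Product: 3 ethyl (2E,4E)-5-cyclohexylpenta-2,4-dienoate
Conditions: LiN(SiMe3)2, THF, −78 °C → 0 °C
Reagents that add atoms: none
Why: Horner–Wadsworth–Emmons olefination of the aldehyde with the γ-deprotonated phosphonocrotonate should give the (2E,4E)-dienoate, the E geometry of the new double bond following from reversible addition of the stabilised phosphonate anion.

Step 2
Reactants: 3 ethyl (2E,4E)-5-cyclohexylpenta-2,4-dienoate
Product: 4 (2E,4E)-5-cyclohexylpenta-2,4-dienoic acid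
Conditions: LiOH, THF–MeOH–H2O, 23 °C; then aq. HCl
Reagents that add atoms: lithium hydroxide, [Li+].[OH-]
Why: Ester saponification, which touches neither the diene geometry nor any stereocentre.

Step 3
Reactants: 4 (2E,4E)-5-cyclohexylpenta-2,4-dienoic acid
Product: 5 (2E,4E)-5-cyclohexylpenta-2,4-dienoyl chloride
Conditions: (COCl)2, DMF (cat.), CH2Cl2, 0 °C → 23 °C; evaporated and used crude
Reagents that add atoms: oxalyl chloride, ClC(=O)C(=O)Cl
Why: Acid chloride formation through the Vilsmeier-type chloroiminium salt under conditions that do not isomerise the diene.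

Step 4
Reactants: 6 5-bromofuran-2-carbonitrile; 7 (triisopropylsilyl)acetylene
Product: 8 5-[(triisopropylsilyl)ethynyl]furan-2-carbonitrile
Conditions: Pd(PPh3)2Cl2 (2 mol %), CuI (4 mol %), Et3N, THF, 40 °C
Reagents that add atoms: none
Why: Sonogashira coupling of an electron-poor heteroaryl bromide with a terminal alkyne, which places the future C4 substituent on the furan.

Step 5
Reactants: 8 5-[(triisopropylsilyl)ethynyl]furan-2-carbonitrile; 5 (2E,4E)-5-cyclohexylpenta-2,4-dienoyl chloride
Product: 11 (2E,4E)-5-cyclohexyl-N-(1-{5-[(triisopropylsilyl)ethynyl]furan-2-yl}ethenyl)penta-2,4-dienamide, via bromomagnesium ketimide 9 (not isolated), via N-acyl ketimine 10 (not isolated)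
Conditions: MeMgBr (1.05 equiv), CuBr (2 mol %), THF, 0 °C → 40 °C; then 5, −40 °C → 0 °C; aq. NH4Cl
Reagents that add atoms: methylmagnesium bromide, C[Mg]Br
Why: Grignard addition to the nitrile stops at the N-magnesio ketimine, and its N-acylation followed by imine-to-enamide tautomerisation into conjugation with the furan is the established one-pot synthesis of secondary N-(1-arylvinyl)amides from aryl nitriles.

Step 6
Reactants: 11 (2E,4E)-5-cyclohexyl-N-(1-{5-[(triisopropylsilyl)ethynyl]furan-2-yl}ethenyl)penta-2,4-dienamide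
Product: 13 (2E,4E)-5-cyclohexyl-N-[(4Z)-3,6-dioxo-8-(triisopropylsilyl)octa-1,4-dien-7-yn-2-yl]penta-2,4-dienamide, via furan endoperoxide 12 (not isolated)
Conditions: O2, 5,10,15,20-tetraphenylporphyrin (0.5 mol %), visible light, CH2Cl2, −78 °C; then Me2S, −78 °C → −20 °C; cold aqueous wash and filtration, used at once
Reagents that add atoms: oxygen, O=O
Why: [4+2] cycloaddition of singlet oxygen across the 2,5-positions of the furan (expected to be the most reactive diene of the molecule towards this electrophile) and reduction of the endoperoxide by Me2S is the standard unmasking of a furan to a cis-enedione, whose Z geometry is inherited from the ring.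

Step 7
Reactants: 13 (2E,4E)-5-cyclohexyl-N-[(4Z)-3,6-dioxo-8-(triisopropylsilyl)octa-1,4-dien-7-yn-2-yl]penta-2,4-dienamide
Product: 15 (2E,4E)-5-cyclohexyl-N-[(3S)-3-hydroxy-6-oxo-3-{(triisopropylsilyl)ethynyl}cyclohexa-1,4-dien-1-yl]penta-2,4-dienamide, via cyclic N-acyl ketimine 14 (not isolated)
Conditions: TRIP [3,3'-bis(2,4,6-triisopropylphenyl)-1,1'-binaphthyl-2,2'-diyl hydrogen phosphate, 10 mol %; enantiomer matched to the required C4 configuration], molecular sieves 4 Å, toluene, −40 °C → 0 °C
Reagents that add atoms: none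
Why: Proposed new method: the phosphoric acid is expected to bind 13 at two points, its P=O accepting the enamide N–H and its P–OH donating to the C4 ynone carbonyl, so that the enamide carbon C3 adds to C4 while the N–H proton is passed to the carbonyl oxygen (an intramolecular aza-ene addition with the tether on the central atom of the ene unit), giving N-acyl ketimine 14, which tautomerises to the conjugated 2-amido dienone 15. The closest known reaction types are the phosphoric-acid-catalysed aza-ene additions of secondary enamides and enecarbamates to glyoxylates and activated ketones and the intramolecular aldol closure of furan-derived cis-enediones to 4-hydroxycyclopentenones; here the enamide nitrogen replaces the enol oxygen and the nucleophile is one atom longer, which turns the five-membered closure into a six-membered one. The carbocycle closes in the 6-(enolendo)-exo-trig mode, with the C2=C3 bond inside and the C4=O bond outside the new ring. C4 is the only new stereocentre and no other stereocentre is present, so it is set by the catalyst, whose 2,4,6-triisopropylphenyl walls must distinguish the slim silylalkynyl arm from the dienone tether on the two faces of the bound ketone; the (S)-carbinol is required. The step needs attack through C3 rather than through nitrogen (hemiaminal formation), no 4π closure of the divinyl ketone onto C5, and no Z-to-E isomerisation of the enedione: the Z geometry inherited from the furan holds C3 and C4 within bonding distance, N-attack is reversible whereas C–C formation ends in a conjugated enamide and is not, and the weak acid at low temperature should not ionise the cross-conjugated ketone.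

Step 8
Reactants: 15 (2E,4E)-5-cyclohexyl-N-[(3S)-3-hydroxy-6-oxo-3-{(triisopropylsilyl)ethynyl}cyclohexa-1,4-dien-1-yl]penta-2,4-dienamide
Product: 16 (2E,4E)-5-cyclohexyl-N-[(1R,5S,6S)-5-hydroxy-2-oxo-5-{(triisopropylsilyl)ethynyl}-7-oxabicyclo[4.1.0]hept-3-en-3-yl]penta-2,4-dienamide (hydroxyl cis to the oxirane oxygen)
Conditions: H2O2 (30 % aq., 1.5 equiv), LiOH (0.3 equiv), THF–MeOH, −20 °C → 0 °C
Reagents that add atoms: hydrogen peroxide, OO
Why: Weitz–Scheffer nucleophilic epoxidation should take place only at the unsubstituted C5=C6 enone, because the C2=C3 bond is deactivated by its nitrogen substituent, and on the face of the C4 hydroxyl, which hydrogen-bonds to and delivers the hydroperoxide, so that C5 and C6 are set with the oxirane oxygen cis to the hydroxyl.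

Step 9
Reactants: 16 (2E,4E)-5-cyclohexyl-N-[(1R,5S,6S)-5-hydroxy-2-oxo-5-{(triisopropylsilyl)ethynyl}-7-oxabicyclo[4.1.0]hept-3-en-3-yl]penta-2,4-dienamide
Product: 17 (2E,4E)-5-cyclohexyl-N-[(1R,5S,6S)-5-ethynyl-5-hydroxy-2-oxo-7-oxabicyclo[4.1.0]hept-3-en-3-yl]penta-2,4-dienamide
Conditions: Bu4NF, AcOH (1:1), THF, 0 °C
Reagents that add atoms: none
Why: Fluoride-mediated protodesilylation of the alkynylsilane, with acetic acid as buffer so that the tertiary propargylic alkoxide and the epoxy ketone are not exposed to base; no stereocentre is touched.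

Step 10
Reactants: 17 (2E,4E)-5-cyclohexyl-N-[(1R,5S,6S)-5-ethynyl-5-hydroxy-2-oxo-7-oxabicyclo[4.1.0]hept-3-en-3-yl]penta-2,4-dienamide
Product: 18 (2E,4E)-5-cyclohexyl-N-[(1R,5S,6S)-5-hydroxy-2-oxo-5-{(E)-2-(tributylstannyl)ethenyl}-7-oxabicyclo[4.1.0]hept-3-en-3-yl]penta-2,4-dienamide
Conditions: Bu3SnH, Pd(PPh3)2Cl2 (2 mol %), THF, 0 °C
Reagents that add atoms: tributyltin hydride, CCCC[SnH](CCCC)CCCC
Why: Palladium-catalysed hydrostannylation adds H and Sn syn across the terminal alkyne, the bulky quaternary carbinol steering tin to the terminal carbon, so the (E)-vinylstannane should result, alkynes reacting much faster than enones under these conditions.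

Step 11
Reactants: 19 cyclopentane-1,3-dione
Product: 20 2-(hydroxyimino)cyclopentane-1,3-dione
Conditions: NaNO2, AcOH–H2O, 0 °C
Reagents that add atoms: sodium nitrite, [Na+].[O-]N=O
Why: Electrophilic nitrosation of the enolised 1,3-dione at C2 followed by tautomerisation to the oxime, as with other cyclic 1,3-diones.

Step 12
Reactants: 20 2-(hydroxyimino)cyclopentane-1,3-dione
Product: 21 2-amino-3-hydroxycyclopent-2-en-1-one hydrochloride
Conditions: H2 (1 atm), 10 % Pd on carbon, HCl, MeOH, 23 °C
Reagents that add atoms: hydrogen chloride, Cl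
Why: Catalytic hydrogenation of the 2-oximino-1,3-dione in acid gives the α-amino dione, which is trapped as the hydrochloride of its enol form so that self-condensation is suppressed.

Step 13
Reactants: 22 glutaconaldehyde potassium salt
Product: 23 (2E,4E)-5-bromopenta-2,4-dienal
Conditions: Ph3PBr2, CH2Cl2, 0 °C → 23 °C
Reagents that add atoms: dibromotriphenylphosphorane, BrP(Br)(c1ccccc1)(c1ccccc1)c1ccccc1
Why: The enolate oxygen of the vinylogous formate is activated as an oxyphosphonium group and replaced by bromide in a vinylogous addition–elimination, the all-trans bromodienal being the thermodynamic product.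

Step 14
Reactants: 23 (2E,4E)-5-bromopenta-2,4-dienal
Product: 24 (2E,4E)-5-bromopenta-2,4-dienoic acid
Conditions: NaClO2, NaH2PO4, 2-methylbut-2-ene, tert-butanol–H2O, 0 °C → 23 °C
Reagents that add atoms: sodium chlorite, [Na+].[O-]Cl=O
Why: Pinnick oxidation converts the enal into the acid without touching the bromodiene, the alkene scavenger removing hypochlorous acid.

Step 15
Reactants: 24 (2E,4E)-5-bromopenta-2,4-dienoic acid; 21 2-amino-3-hydroxycyclopent-2-en-1-one hydrochloride
Product: 26 (2E,4E)-5-bromo-N-(2-hydroxy-5-oxocyclopent-1-en-1-yl)penta-2,4-dienamide, via bromodienoyl chloride 25 (not isolated)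
Conditions: (COCl)2, DMF (cat.), CH2Cl2, 0 °C, evaporated; then 21, pyridine, CH2Cl2, 0 °C → 23 °C
Reagents that add atoms: none
Why: Schotten–Baumann-type acylation of the liberated amine by the acid chloride should give the amide, any O-acylated enol being expected to pass its acyl group on to nitrogen.

Step 16
Reactants: 18 (2E,4E)-5-cyclohexyl-N-[(1R,5S,6S)-5-hydroxy-2-oxo-5-{(E)-2-(tributylstannyl)ethenyl}-7-oxabicyclo[4.1.0]hept-3-en-3-yl]penta-2,4-dienamide; 26 (2E,4E)-5-bromo-N-(2-hydroxy-5-oxocyclopent-1-en-1-yl)penta-2,4-dienamide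
Product: 27 (2E,4E)-5-cyclohexyl-N-[(1R,5R,6S)-5-hydroxy-5-{(1E,3E,5E)-7-[(2-hydroxy-5-oxocyclopent-1-en-1-yl)amino]-7-oxohepta-1,3,5-trien-1-yl}-2-oxo-7-oxabicyclo[4.1.0]hept-3-en-3-yl]penta-2,4-dienamide (target)
Conditions: Pd(MeCN)2Cl2 (5 mol %), DMF, 23 °C, dark
Reagents that add atoms: none
Why: Stille coupling, in which oxidative addition of the dienyl bromide to zerovalent palladium, transmetallation of the vinylstannane and reductive elimination all proceed with retention, should give the (E,E,E)-triene under neutral conditions that the epoxyquinol and the acidic enol tolerate.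

Compound list
1 | cyclohexanecarboxaldehyde | O=CC1CCCCC1 | starting material
2 | triethyl 4-phosphonocrotonate | CCOC(=O)/C=C/CP(=O)(OCC)OCC | starting material
3 | ethyl (2E,4E)-5-cyclohexylpenta-2,4-dienoate | CCOC(=O)/C=C/C=C/C1CCCCC1 | intermediate
4 | (2E,4E)-5-cyclohexylpenta-2,4-dienoic acid | OC(=O)/C=C/C=C/C1CCCCC1 | intermediate
5 | (2E,4E)-5-cyclohexylpenta-2,4-dienoyl chloride | ClC(=O)/C=C/C=C/C1CCCCC1 | intermediate
6 | 5-bromofuran-2-carbonitrile | N#Cc1ccc(Br)o1 | starting material
7 | (triisopropylsilyl)acetylene | C#C[Si](C(C)C)(C(C)C)C(C)C | starting material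
8 | 5-[(triisopropylsilyl)ethynyl]furan-2-carbonitrile | N#Cc1ccc(C#C[Si](C(C)C)(C(C)C)C(C)C)o1 | intermediate
9 | N-bromomagnesio ketimine of 1-{5-[(triisopropylsilyl)ethynyl]furan-2-yl}ethanone | CC(=N[Mg]Br)c1ccc(C#C[Si](C(C)C)(C(C)C)C(C)C)o1 | intermediate
10 | (2E,4E)-5-cyclohexyl-N-(1-{5-[(triisopropylsilyl)ethynyl]furan-2-yl}ethylidene)penta-2,4-dienamide | CC(=NC(=O)/C=C/C=C/C1CCCCC1)c1ccc(C#C[Si](C(C)C)(C(C)C)C(C)C)o1 | intermediate
11 | (2E,4E)-5-cyclohexyl-N-(1-{5-[(triisopropylsilyl)ethynyl]furan-2-yl}ethenyl)penta-2,4-dienamide | C=C(NC(=O)/C=C/C=C/C1CCCCC1)c1ccc(C#C[Si](C(C)C)(C(C)C)C(C)C)o1 | intermediate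
12 | (2E,4E)-5-cyclohexyl-N-(1-{4-[(triisopropylsilyl)ethynyl]-2,3,7-trioxabicyclo[2.2.1]hept-5-en-1-yl}ethenyl)penta-2,4-dienamide (racemic endoperoxide) | C=C(NC(=O)/C=C/C=C/C1CCCCC1)C12OOC(C#C[Si](C(C)C)(C(C)C)C(C)C)(C=C1)O2 | intermediate
13 | (2E,4E)-5-cyclohexyl-N-[(4Z)-3,6-dioxo-8-(triisopropylsilyl)octa-1,4-dien-7-yn-2-yl]penta-2,4-dienamide | C=C(NC(=O)/C=C/C=C/C1CCCCC1)C(=O)/C=C\C(=O)C#C[Si](C(C)C)(C(C)C)C(C)C | intermediate
14 | (2E,4E)-5-cyclohexyl-N-[(5R)-5-hydroxy-2-oxo-5-{(triisopropylsilyl)ethynyl}cyclohex-3-en-1-ylidene]penta-2,4-dienamide | O=C(/C=C/C=C/C1CCCCC1)N=C1C[C@](O)(C#C[Si](C(C)C)(C(C)C)C(C)C)C=CC1=O | intermediate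
15 | (2E,4E)-5-cyclohexyl-N-[(3S)-3-hydroxy-6-oxo-3-{(triisopropylsilyl)ethynyl}cyclohexa-1,4-dien-1-yl]penta-2,4-dienamide | O=C(/C=C/C=C/C1CCCCC1)NC1=C[C@](O)(C#C[Si](C(C)C)(C(C)C)C(C)C)C=CC1=O | intermediate
16 | (2E,4E)-5-cyclohexyl-N-[(1R,5S,6S)-5-hydroxy-2-oxo-5-{(triisopropylsilyl)ethynyl}-7-oxabicyclo[4.1.0]hept-3-en-3-yl]penta-2,4-dienamide | O=C(/C=C/C=C/C1CCCCC1)NC1=C[C@](O)(C#C[Si](C(C)C)(C(C)C)C(C)C)[C@H]2O[C@H]2C1=O | intermediate
17 | (2E,4E)-5-cyclohexyl-N-[(1R,5S,6S)-5-ethynyl-5-hydroxy-2-oxo-7-oxabicyclo[4.1.0]hept-3-en-3-yl]penta-2,4-dienamide | O=C(/C=C/C=C/C1CCCCC1)NC1=C[C@](O)(C#C)[C@H]2O[C@H]2C1=O | intermediate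
18 | (2E,4E)-5-cyclohexyl-N-[(1R,5S,6S)-5-hydroxy-2-oxo-5-{(E)-2-(tributylstannyl)ethenyl}-7-oxabicyclo[4.1.0]hept-3-en-3-yl]penta-2,4-dienamide | O=C(/C=C/C=C/C1CCCCC1)NC1=C[C@](O)(/C=C/[Sn](CCCC)(CCCC)CCCC)[C@H]2O[C@H]2C1=O | intermediate
19 | cyclopentane-1,3-dione | O=C1CCC(=O)C1 | starting material
20 | 2-(hydroxyimino)cyclopentane-1,3-dione | O=C1CCC(=O)C1=NO | intermediate
21 | 2-amino-3-hydroxycyclopent-2-en-1-one hydrochloride | Cl.NC1=C(O)CCC1=O | intermediate
22 | glutaconaldehyde potassium salt [potassium (1E,3E)-5-oxopenta-1,3-dien-1-olate] | [K+].[O-]/C=C/C=C/C=O | starting material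
23 | (2E,4E)-5-bromopenta-2,4-dienal | Br/C=C/C=C/C=O | intermediate
24 | (2E,4E)-5-bromopenta-2,4-dienoic acid | Br/C=C/C=C/C(=O)O | intermediate
25 | (2E,4E)-5-bromopenta-2,4-dienoyl chloride | Br/C=C/C=C/C(=O)Cl | intermediate
26 | (2E,4E)-5-bromo-N-(2-hydroxy-5-oxocyclopent-1-en-1-yl)penta-2,4-dienamide | Br/C=C/C=C/C(=O)NC1=C(O)CCC1=O | intermediate
27 | (2E,4E)-5-cyclohexyl-N-[(1R,5R,6S)-5-hydroxy-5-{(1E,3E,5E)-7-[(2-hydroxy-5-oxocyclopent-1-en-1-yl)amino]-7-oxohepta-1,3,5-trien-1-yl}-2-oxo-7-oxabicyclo[4.1.0]hept-3-en-3-yl]penta-2,4-dienamide | O=C(/C=C/C=C/C1CCCCC1)NC1=C[C@](O)(/C=C/C=C/C=C/C(=O)NC2=C(O)CCC2=O)[C@H]2O[C@H]2C1=O | target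

Total step count: 16 steps.
Longest linear sequence: 10 steps (steps 1, 2, 3, 5, 6, 7, 8, 9, 10 and 16).

Steps most likely to fail

Step 7. The catalyst may discriminate the two faces of the C4 ketone poorly, or the closure may run through nitrogen or through a 4π pathway instead of through C3. The fallback gives up the C3–C4 closure and builds the epoxy carbinol on a preformed ring by known chemistry; it sets out from 5 and 7 and returns at 16. Acylation of 2,5-dimethoxyaniline with 5 (pyridine, CH2Cl2) should give the anilide F1. Oxidation with PhI(OAc)2 in MeOH should give the quinone monoketal F2. Phase-transfer epoxidation (tert-butyl hydroperoxide, aq. NaOH, toluene, an N-benzyl cinchona ammonium chloride of the pseudo-enantiomeric series that gives the 5S,6R oxirane in core numbering) should give the epoxy ketal F3. Lithium (triisopropylsilyl)acetylide F4, made from 7 and BuLi in THF at −78 °C and used in excess, should add to the ketone from the face opposite the oxirane to give the carbinol ketal F5 with the hydroxyl cis to the oxirane oxygen. Hydrolysis of the ketal on montmorillonite K10 clay in CH2Cl2 then gives 16.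

Step 6. Singlet oxygen may attack the enamide double bond in competition with the furan, and the cis-enedione may isomerise or polymerise during handling. The fallback lowers the electron density of the enamide by a temporary second acyl group on nitrogen; it sets out from 11 and returns at 13. Treatment of 11 with Boc2O and DMAP (cat.) in MeCN should give the N-Boc enamide F6. Photooxygenation as in step 6 should give its endoperoxide F7, which Me2S reduces to the N-Boc cis-enedione F8. Selective removal of the carbamate from the imide nitrogen with Mg(ClO4)2 (cat.) in MeCN gives 13, which is taken into step 7 at once.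

Step 10. The palladium hydride may reduce the enones by conjugate addition, or tin may be delivered to the internal alkyne carbon. The fallback joins the chain first and sets the alkene geometry afterwards; it sets out from 17 and 26 and returns at 27. Sonogashira coupling of 17 with 26 (Pd(PPh3)4, CuI, diisopropylamine, THF) should give the dienyne F9. Hydroxyl-guided trans-hydrosilylation with (EtO)3SiH and [Cp*Ru(MeCN)3]PF6 in CH2Cl2 should place silicon on the alkyne carbon distal to the carbinol and give the vinylsilane F10. Protodesilylation with CuI and Bu4NF in THF, with retention of geometry, then gives the E alkene of 27.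

Further compounds
F1 | step 7 | (2E,4E)-5-cyclohexyl-N-(2,5-dimethoxyphenyl)penta-2,4-dienamide | O=C(/C=C/C=C/C1CCCCC1)Nc1cc(OC)ccc1OC
F2 | step 7 | (2E,4E)-5-cyclohexyl-N-(6,6-dimethoxy-3-oxocyclohexa-1,4-dien-1-yl)penta-2,4-dienamide | O=C(/C=C/C=C/C1CCCCC1)NC1=CC(=O)C=CC1(OC)OC
F3 | step 7 | epoxy ketal: 5,6-oxirane (5S,6R in core numbering) of F2 | O=C(/C=C/C=C/C1CCCCC1)NC1=CC(=O)[C@H]2O[C@H]2C1(OC)OC
F4 | step 7 | lithium (triisopropylsilyl)acetylide | [Li]C#C[Si](C(C)C)(C(C)C)C(C)C
F5 | step 7 | carbinol ketal: C1 dimethyl ketal of 16 | O=C(/C=C/C=C/C1CCCCC1)NC1=C[C@](O)(C#C[Si](C(C)C)(C(C)C)C(C)C)[C@H]2O[C@H]2C1(OC)OC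
F6 | step 6 | tert-butyl N-[(2E,4E)-5-cyclohexylpenta-2,4-dienoyl]-N-(1-{5-[(triisopropylsilyl)ethynyl]furan-2-yl}ethenyl)carbamate | O=C(/C=C/C=C/C1CCCCC1)N(C(=O)OC(C)(C)C)C(=C)c1ccc(C#C[Si](C(C)C)(C(C)C)C(C)C)o1
F7 | step 6 | endoperoxide of F6 (racemic 2,3,7-trioxabicyclo[2.2.1]hept-5-ene) | C=C(N(C(=O)OC(C)(C)C)C(=O)/C=C/C=C/C1CCCCC1)C12OOC(C#C[Si](C(C)C)(C(C)C)C(C)C)(C=C1)O2
F8 | step 6 | N-Boc derivative of cis-enedione 13 | C=C(N(C(=O)OC(C)(C)C)C(=O)/C=C/C=C/C1CCCCC1)C(=O)/C=C\C(=O)C#C[Si](C(C)C)(C(C)C)C(C)C
F9 | step 10 | dienyne: 1,2-didehydro analogue of 27 (alkyne between the first two chain carbons) | O=C(/C=C/C=C/C1CCCCC1)NC1=C[C@](O)(C#C/C=C/C=C/C(=O)NC2=C(O)CCC2=O)[C@H]2O[C@H]2C1=O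
F10 | step 10 | vinylsilane: 27 carrying a triethoxysilyl group on the second chain carbon | O=C(/C=C/C=C/C1CCCCC1)NC1=C[C@](O)(/C=C(/C=C/C=C/C(=O)NC2=C(O)CCC2=O)[Si](OCC)(OCC)OCC)[C@H]2O[C@H]2C1=O
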